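**Strategy.** Everything rests on closing the 1,4-dioxin ring (ring C) last, between the ring-B oxygen and C1 of the dibenzofuran (ring D). The precursor is an open diaryl ether: a 2-aryloxydibenzofuran-3-ol whose ring B carries a silyl-masked phenol ortho to the ether oxygen. The key step exploits the C3(OH)–C2(OAr) unit of ring D: PhI(OAc)2 dearomatises it to an ortho-quinol acetate whose dienone ends at C1; fluoride then frees the ring-B phenoxide, which adds to C1, and loss of acetic acid restores the arene. One operation thus gives a net C–H etherification meta to the phenol, without any halide at C1.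

Key step: step 12

Remark: the target is achiral, so no stereocentre has to be set. Rings are lettered A (3,5-dihydroxyphenoxy), B (pentaoxygenated benzene), C (1,4-dioxin), D (dibenzofuran ring fused to the dioxin), E (furan) and F (resorcinol-type ring); dibenzofuran locants C1–C9b are used for rings D–F. Compounds 1, 3, 8 and 9 are assumed to be commercial. Bn = benzyl, PMB = 4-methoxybenzyl, TBS = tert-butyldimethylsilyl.

**Step 1**
Reactants: 1 5-bromo-4-fluoro-2-hydroxybenzaldehyde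
Product: 2 5-bromo-4-fluoro-2-[(4-methoxybenzyl)oxy]benzaldehyde
Conditions: PMBCl, K2CO3, DMF, rt
Reagents that add atoms: 4-methoxybenzyl chloride, COc1ccc(CCl)cc1
Why: Williamson ether synthesis on the acidic salicylaldehyde phenol; the PMB ether should survive base, palladium and peracid and can later be removed by acid beside benzyl and silyl ethers.

**Step 2**
Reactants: 2 5-bromo-4-fluoro-2-[(4-methoxybenzyl)oxy]benzaldehyde; 3 3,5-bis(benzyloxy)phenol
Product: 4 4-[3,5-bis(benzyloxy)phenoxy]-5-bromo-2-[(4-methoxybenzyl)oxy]benzaldehyde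
Conditions: K2CO3, DMF, 80 °C
Reagents that add atoms: none
Why: SNAr reaction in which the fluoride para to the formyl group (and ortho to bromine) is displaced by the phenoxide through a Meisenheimer adduct, while the bromide should stay.

**Step 3**
Reactants: 4 4-[3,5-bis(benzyloxy)phenoxy]-5-bromo-2-[(4-methoxybenzyl)oxy]benzaldehyde
Product: 5 7,9-bis(benzyloxy)-3-[(4-methoxybenzyl)oxy]dibenzo[b,d]furan-2-carbaldehyde
Conditions: Pd(OAc)2 (5 mol %), PCy3·HBF4 (10 mol %), K2CO3, DMA, 130 °C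
Reagents that add atoms: none
Why: palladium-catalysed intramolecular direct C–H arylation of a 2-bromodiaryl ether (concerted metalation–deprotonation) closes the furan ring; the two ortho C–H positions of ring F are equivalent, so one dibenzofuran should form.

**Step 4**
Reactants: 5 7,9-bis(benzyloxy)-3-[(4-methoxybenzyl)oxy]dibenzo[b,d]furan-2-carbaldehyde
Product: 7 7,9-bis(benzyloxy)-3-[(4-methoxybenzyl)oxy]dibenzo[b,d]furan-2-ol, via aryl formate 6 (not isolated)
Conditions: mCPBA, CH2Cl2, 0 °C to rt; aq. NaHCO3 wash; then K2CO3 (cat.), MeOH, rt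
Reagents that add atoms: 3-chloroperoxybenzoic acid, O=C(OO)c1cccc(Cl)c1
Why: Baeyer–Villiger (Dakin-type) oxidation in which the electron-rich aryl group (ortho alkoxy, para aryloxy) migrates in preference to hydrogen, followed by methanolysis of the formate.

**Step 5**
Reactants: 8 2,4,6-trifluorophenol; 9 3,5-bis(benzyloxy)phenylboronic acid
Product: 10 2-[3,5-bis(benzyloxy)phenoxy]-1,3,5-trifluorobenzene
Conditions: Cu(OAc)2 (20 mol %), pyridine, 4 Å molecular sieves, CH2Cl2, O2 (1 atm), rt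
Reagents that add atoms: none
Why: Chan–Lam oxidative O-arylation, which tolerates 2,6-disubstituted phenols and needs no activation of the electron-rich ring A.

**Step 6**
Reactants: 10 2-[3,5-bis(benzyloxy)phenoxy]-1,3,5-trifluorobenzene
Product: 12 3-[3,5-bis(benzyloxy)phenoxy]-2,4,6-trifluorobenzaldehyde, via aryllithium 11 (not isolated)
Conditions: LiN(iPr)2, THF, −78 °C; then DMF, −78 °C; aq. NH4Cl
Reagents that add atoms: N,N-dimethylformamide, CN(C)C=O
Why: directed ortho-lithiation at the C–H flanked by two fluorines (the two such positions are equivalent by symmetry) and formylation with DMF; at −78 °C neither aryne formation nor attack on the benzyl ethers is expected.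

**Step 7**
Reactants: 12 3-[3,5-bis(benzyloxy)phenoxy]-2,4,6-trifluorobenzaldehyde
Product: 13 4,6-bis(benzyloxy)-3-[3,5-bis(benzyloxy)phenoxy]-2-fluorobenzaldehyde
Conditions: BnOH (2.1 equiv), NaH (2.1 equiv), THF, −20 °C to rt
Reagents that add atoms: benzyl alcohol, OCc1ccccc1
Why: two SNAr reactions at the fluorides para and ortho to the formyl group; the third fluoride, flanked by the formyl and the aryloxy group, is the most hindered and the ring is deactivated once two alkoxy groups are in place.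

**Step 8**
Reactants: 13 4,6-bis(benzyloxy)-3-[3,5-bis(benzyloxy)phenoxy]-2-fluorobenzaldehyde; 7 7,9-bis(benzyloxy)-3-[(4-methoxybenzyl)oxy]dibenzo[b,d]furan-2-ol
Product: 14 4,6-bis(benzyloxy)-3-[3,5-bis(benzyloxy)phenoxy]-2-({7,9-bis(benzyloxy)-3-[(4-methoxybenzyl)oxy]dibenzo[b,d]furan-2-yl}oxy)benzaldehyde
Conditions: Cs2CO3, DMSO, 100 °C
Reagents that add atoms: none
Why: SNAr reaction of the remaining fluoride, activated by the ortho formyl group, with the caesium phenoxide of 7 in a dipolar aprotic solvent; it fixes which ring-B oxygen is bound to C2 of ring D.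

**Step 9**
Reactants: 14 4,6-bis(benzyloxy)-3-[3,5-bis(benzyloxy)phenoxy]-2-({7,9-bis(benzyloxy)-3-[(4-methoxybenzyl)oxy]dibenzo[b,d]furan-2-yl}oxy)benzaldehyde
Product: 16 4,6-bis(benzyloxy)-3-[3,5-bis(benzyloxy)phenoxy]-2-({7,9-bis(benzyloxy)-3-[(4-methoxybenzyl)oxy]dibenzo[b,d]furan-2-yl}oxy)phenol, via aryl formate 15 (not isolated)
Conditions: mCPBA, CH2Cl2, 0 °C; aq. NaHCO3 wash; then K2CO3 (cat.), MeOH, 0 °C, under argon
Reagents that add atoms: 3-chloroperoxybenzoic acid, O=C(OO)c1cccc(Cl)c1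
Why: Baeyer–Villiger oxidation of a 2,4,6-trioxygenated benzaldehyde (fast aryl migration) and formate methanolysis should give the single free phenol of ring B, on the carbon next to the diaryl ether.

**Step 10**
Reactants: 16 4,6-bis(benzyloxy)-3-[3,5-bis(benzyloxy)phenoxy]-2-({7,9-bis(benzyloxy)-3-[(4-methoxybenzyl)oxy]dibenzo[b,d]furan-2-yl}oxy)phenol
Product: 17 tert-butyldimethylsilyl ether of phenol 16
Conditions: TBSOTf, 2,6-lutidine, CH2Cl2, 0 °C
Reagents that add atoms: tert-butyldimethylsilyl trifluoromethanesulfonate, CC(C)(C)[Si](C)(C)OS(=O)(=O)C(F)(F)F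
Why: silylation of a hindered phenol with a silyl triflate; the TBS group hides the ring-B oxygen from the oxidant of step 12 and is released there by fluoride.

**Step 11**
Reactants: 17 tert-butyldimethylsilyl ether of phenol 16
Product: 18 7,9-bis(benzyloxy)-2-{3,5-bis(benzyloxy)-6-[3,5-bis(benzyloxy)phenoxy]-2-[(tert-butyldimethylsilyl)oxy]phenoxy}dibenzo[b,d]furan-3-ol
Conditions: TFA, anisole, CH2Cl2, 0 °C
Reagents that add atoms: none
Why: acidolysis of the PMB aryl ether, with the 4-methoxybenzyl cation trapped by anisole; benzyl ethers and the aryl silyl ether should be stable under these conditions.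

**Step 12**
Reactants: 18 7,9-bis(benzyloxy)-2-{3,5-bis(benzyloxy)-6-[3,5-bis(benzyloxy)phenoxy]-2-[(tert-butyldimethylsilyl)oxy]phenoxy}dibenzo[b,d]furan-3-ol
Product: 21 hexabenzyl ether of the target (ring-D hydroxyl free), via orthoquinol acetate 19 (not isolated), via tetrabutylammonium phenoxide 20 (not isolated)
Conditions: PhI(OAc)2 (1.05 equiv), CH2Cl2, −78 °C; then TBAF (1.2 equiv), THF, −78 to 0 °C; aq. NH4Cl
Reagents that add atoms: none
Why: PhI(OAc)2 ligates the only free phenol (C3–OH of ring D) and delivers acetate to C2, the ortho carbon whose aryloxy oxygen best stabilises the developing cation, to give the 6-acetoxy-6-aryloxycyclohexa-2,4-dienone 19 (Wessely-type oxidative dearomatisation). Fluoride then cleaves the aryl silyl ether, the ring-B phenoxide 20 adds in a 1,6-conjugate sense to C1, the terminus of the dienone O=C3–C4=C4a–C9b=C1, and loss of acetic acid across C1–C2 restores the aromatic ring. The closest known reaction type is the fluoride-triggered oxygen heterocyclisation of orthoquinol acetates that carry a silyl-masked oxygen nucleophile, which also ends by rearomatising loss of acetic acid. The 1,4-dioxin ring (ring C) closes in a 6-exo-trig mode, the C1=C9b bond lying outside the new ring. No stereocentre is formed in the product: C2, the only one in 19 (racemic), becomes sp2 again. The step needs acetoxylation at C2 and not at C4 or C9b (secured by the ortho aryloxy group and by ligand delivery from iodine) and attack of the phenoxide at C1 rather than at the C3 carbonyl or the acetyl group (only the C1 adduct can aromatise irreversibly, and acetate leaves in preference to the ring-B aryloxide).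

**Step 13**
Reactants: 21 hexabenzyl ether of the target (ring-D hydroxyl free)
Product: 22 target CNP0256302.0
Conditions: H2 (1 atm), Pd/C (10 wt % palladium on carbon), THF/MeOH, rt
Reagents that add atoms: none
Why: hydrogenolysis of the six benzyl aryl ethers; the diaryl ether, dioxin and furan C–O bonds are not benzylic and should survive.

**Compound list**

1 | 5-bromo-4-fluoro-2-hydroxybenzaldehyde | O=Cc1cc(Br)c(F)cc1O | starting material
2 | 5-bromo-4-fluoro-2-[(4-methoxybenzyl)oxy]benzaldehyde | O=Cc1cc(Br)c(F)cc1OCc1ccc(OC)cc1 | intermediate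
3 | 3,5-bis(benzyloxy)phenol | Oc1cc(OCc2ccccc2)cc(OCc2ccccc2)c1 | starting material
4 | 4-[3,5-bis(benzyloxy)phenoxy]-5-bromo-2-[(4-methoxybenzyl)oxy]benzaldehyde | O=Cc1cc(Br)c(Oc2cc(OCc3ccccc3)cc(OCc3ccccc3)c2)cc1OCc1ccc(OC)cc1 | intermediate
5 | 7,9-bis(benzyloxy)-3-[(4-methoxybenzyl)oxy]dibenzo[b,d]furan-2-carbaldehyde | O=Cc1cc2c(cc1OCc1ccc(OC)cc1)oc1cc(OCc3ccccc3)cc(OCc3ccccc3)c12 | intermediate
6 | 7,9-bis(benzyloxy)-3-[(4-methoxybenzyl)oxy]dibenzo[b,d]furan-2-yl formate (not isolated) | O=COc1cc2c(cc1OCc1ccc(OC)cc1)oc1cc(OCc3ccccc3)cc(OCc3ccccc3)c12 | intermediate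
7 | 7,9-bis(benzyloxy)-3-[(4-methoxybenzyl)oxy]dibenzo[b,d]furan-2-ol | Oc1cc2c(cc1OCc1ccc(OC)cc1)oc1cc(OCc3ccccc3)cc(OCc3ccccc3)c12 | intermediate
8 | 2,4,6-trifluorophenol | Oc1c(F)cc(F)cc1F | starting material
9 | 3,5-bis(benzyloxy)phenylboronic acid | OB(O)c1cc(OCc2ccccc2)cc(OCc2ccccc2)c1 | starting material
10 | 2-[3,5-bis(benzyloxy)phenoxy]-1,3,5-trifluorobenzene | Fc1cc(F)c(Oc2cc(OCc3ccccc3)cc(OCc3ccccc3)c2)c(F)c1 | intermediate
11 | {3-[3,5-bis(benzyloxy)phenoxy]-2,4,6-trifluorophenyl}lithium (not isolated) | [Li]c1c(F)cc(F)c(Oc2cc(OCc3ccccc3)cc(OCc3ccccc3)c2)c1F | intermediate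
12 | 3-[3,5-bis(benzyloxy)phenoxy]-2,4,6-trifluorobenzaldehyde | O=Cc1c(F)cc(F)c(Oc2cc(OCc3ccccc3)cc(OCc3ccccc3)c2)c1F | intermediate
13 | 4,6-bis(benzyloxy)-3-[3,5-bis(benzyloxy)phenoxy]-2-fluorobenzaldehyde | O=Cc1c(OCc2ccccc2)cc(OCc2ccccc2)c(Oc2cc(OCc3ccccc3)cc(OCc3ccccc3)c2)c1F | intermediate
14 | 4,6-bis(benzyloxy)-3-[3,5-bis(benzyloxy)phenoxy]-2-({7,9-bis(benzyloxy)-3-[(4-methoxybenzyl)oxy]dibenzo[b,d]furan-2-yl}oxy)benzaldehyde | O=Cc1c(OCc2ccccc2)cc(OCc2ccccc2)c(Oc2cc(OCc3ccccc3)cc(OCc3ccccc3)c2)c1Oc1cc2c(cc1OCc1ccc(OC)cc1)oc1cc(OCc3ccccc3)cc(OCc3ccccc3)c12 | intermediate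
15 | formate ester of phenol 16 (not isolated) | O=COc1c(OCc2ccccc2)cc(OCc2ccccc2)c(Oc2cc(OCc3ccccc3)cc(OCc3ccccc3)c2)c1Oc1cc2c(cc1OCc1ccc(OC)cc1)oc1cc(OCc3ccccc3)cc(OCc3ccccc3)c12 | intermediate
16 | 4,6-bis(benzyloxy)-3-[3,5-bis(benzyloxy)phenoxy]-2-({7,9-bis(benzyloxy)-3-[(4-methoxybenzyl)oxy]dibenzo[b,d]furan-2-yl}oxy)phenol | Oc1c(OCc2ccccc2)cc(OCc2ccccc2)c(Oc2cc(OCc3ccccc3)cc(OCc3ccccc3)c2)c1Oc1cc2c(cc1OCc1ccc(OC)cc1)oc1cc(OCc3ccccc3)cc(OCc3ccccc3)c12 | intermediate
17 | tert-butyldimethylsilyl ether of phenol 16 | CC(C)(C)[Si](C)(C)Oc1c(OCc2ccccc2)cc(OCc2ccccc2)c(Oc2cc(OCc3ccccc3)cc(OCc3ccccc3)c2)c1Oc1cc2c(cc1OCc1ccc(OC)cc1)oc1cc(OCc3ccccc3)cc(OCc3ccccc3)c12 | intermediate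
18 | 7,9-bis(benzyloxy)-2-{3,5-bis(benzyloxy)-6-[3,5-bis(benzyloxy)phenoxy]-2-[(tert-butyldimethylsilyl)oxy]phenoxy}dibenzo[b,d]furan-3-ol | CC(C)(C)[Si](C)(C)Oc1c(OCc2ccccc2)cc(OCc2ccccc2)c(Oc2cc(OCc3ccccc3)cc(OCc3ccccc3)c2)c1Oc1cc2c(cc1O)oc1cc(OCc3ccccc3)cc(OCc3ccccc3)c12 | intermediate
19 | 7,9-bis(benzyloxy)-2-{3,5-bis(benzyloxy)-6-[3,5-bis(benzyloxy)phenoxy]-2-[(tert-butyldimethylsilyl)oxy]phenoxy}-3-oxo-2,3-dihydrodibenzo[b,d]furan-2-yl acetate, racemic at C2 (not isolated) | CC(C)(C)[Si](C)(C)Oc1c(OCc2ccccc2)cc(OCc2ccccc2)c(Oc2cc(OCc3ccccc3)cc(OCc3ccccc3)c2)c1OC1(OC(C)=O)C(=O)C=C2Oc3cc(OCc4ccccc4)cc(OCc4ccccc4)c3C2=C1 | intermediate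
20 | tetrabutylammonium phenoxide formed from 19 by loss of the silyl group, racemic at C2 (not isolated) | [O-]c1c(OCc2ccccc2)cc(OCc2ccccc2)c(Oc2cc(OCc3ccccc3)cc(OCc3ccccc3)c2)c1OC1(OC(C)=O)C(=O)C=C2Oc3cc(OCc4ccccc4)cc(OCc4ccccc4)c3C2=C1.CCCC[N+](CCCC)(CCCC)CCCC | intermediate
21 | hexabenzyl ether of the target: benzyl ethers on the two ring-A, two ring-B and two ring-F hydroxyls, ring-D hydroxyl free | Oc1cc2oc3cc(OCc4ccccc4)cc(OCc4ccccc4)c3c2c2Oc3c(OCc4ccccc4)cc(OCc4ccccc4)c(Oc4cc(OCc5ccccc5)cc(OCc5ccccc5)c4)c3Oc12 | intermediate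
22 | CNP0256302.0 (achiral) | Oc1cc(O)cc(Oc2c(O)cc(O)c3c2Oc2c(O)cc4oc5cc(O)cc(O)c5c4c2O3)c1 | target

**Total step count:** 13 steps. **Longest linear sequence:** 10 steps (steps 1–4, then 8–13); the ring A–B branch (steps 5–7) joins at step 8.

**Steps most likely to fail**

Step 12 (key step). The dearomatisation may deliver acetate to C9b or C4 instead of C2. The freed phenoxide may also take up the acetyl group of the ketal acetate, after which the hemiketal collapses and the diaryl ether is lost. The fallback makes the same bond by an intramolecular Ullmann etherification and sets out from 7. Phenol-directed ortho-bromination (NBS, catalytic iPr2NH, CH2Cl2, 0 °C) should give 7,9-bis(benzyloxy)-1-bromo-3-[(4-methoxybenzyl)oxy]dibenzo[b,d]furan-2-ol F1. SNAr with 13 (Cs2CO3, DMSO, 110 °C) should give the bromo diaryl ether aldehyde F2, and Baeyer–Villiger oxidation with methanolysis as in step 9 the bromo phenol F3. CuI, N,N-dimethylglycine and Cs2CO3 in dioxane at 100 °C should then close the dioxin ring to the 4-methoxybenzyl ether F4 of compound 21. TFA/anisole as in step 11 comes back to the route at 21.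

Step 8. Addition of the bulky phenoxide may be too slow at a carbon flanked by two ortho substituents on a ring deactivated by two alkoxy groups, so that thermal degradation of the aldehyde takes over. The fallback replaces the arene SNAr by addition–elimination on a quinone and sets out from 13. Baeyer–Villiger oxidation and methanolysis should give 4,6-bis(benzyloxy)-3-[3,5-bis(benzyloxy)phenoxy]-2-fluorophenol F5. PhI(OAc)2 in MeCN/H2O at 0 °C should oxidise it, with loss of the para benzyl group, to 5-(benzyloxy)-2-[3,5-bis(benzyloxy)phenoxy]-3-fluoro-1,4-benzoquinone F6. Phenol 7 with K2CO3 in MeCN at 0 °C should displace the vinylic fluoride to give the bis(aryloxy)quinone F7, and Na2S2O4 in THF/H2O should reduce it to the hydroquinone F8. One equivalent of BnBr with K2CO3 in acetone should alkylate the less hindered hydroxyl (the one with a neighbouring C–H), which comes back to the route at 16.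

Step 7. Site selectivity may be lost: benzyloxide may attack the flanked fluoride or substitute a third time. The fallback lets the electronic bias of a quinone decide the site and sets out from 10. Lithiation as in step 6, then B(OMe)3 and H2O2/AcOH, should give 3-[3,5-bis(benzyloxy)phenoxy]-2,4,6-trifluorophenol F9. PhI(OAc)2 in MeCN/H2O (aq. NaHCO3 work-up) should oxidise it, with loss of the para fluoride, to 2-[3,5-bis(benzyloxy)phenoxy]-3,5-difluoro-1,4-benzoquinone F10. BnOH with K2CO3 in MeCN at 0 °C should replace only the fluoride on the enone carbon that has a C–H neighbour; the other fluoride sits on the electron-rich aryloxy enol ether. This gives the fluoroquinone F6, which is carried on through the bis(aryloxy)quinone F7 and the hydroquinone F8 as described for step 8, and comes back to the route at 16.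

**Further compounds**

F1 | step 12 | 7,9-bis(benzyloxy)-1-bromo-3-[(4-methoxybenzyl)oxy]dibenzo[b,d]furan-2-ol | Oc1c(Br)c2c(cc1OCc1ccc(OC)cc1)oc1cc(OCc3ccccc3)cc(OCc3ccccc3)c12
F2 | step 12 | 4,6-bis(benzyloxy)-3-[3,5-bis(benzyloxy)phenoxy]-2-({7,9-bis(benzyloxy)-1-bromo-3-[(4-methoxybenzyl)oxy]dibenzo[b,d]furan-2-yl}oxy)benzaldehyde | O=Cc1c(OCc2ccccc2)cc(OCc2ccccc2)c(Oc2cc(OCc3ccccc3)cc(OCc3ccccc3)c2)c1Oc1c(Br)c2c(cc1OCc1ccc(OC)cc1)oc1cc(OCc3ccccc3)cc(OCc3ccccc3)c12
F3 | step 12 | 4,6-bis(benzyloxy)-3-[3,5-bis(benzyloxy)phenoxy]-2-({7,9-bis(benzyloxy)-1-bromo-3-[(4-methoxybenzyl)oxy]dibenzo[b,d]furan-2-yl}oxy)phenol | Oc1c(OCc2ccccc2)cc(OCc2ccccc2)c(Oc2cc(OCc3ccccc3)cc(OCc3ccccc3)c2)c1Oc1c(Br)c2c(cc1OCc1ccc(OC)cc1)oc1cc(OCc3ccccc3)cc(OCc3ccccc3)c12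
F4 | step 12 | 4-methoxybenzyl ether of 21 at the ring-D hydroxyl | COc1ccc(COc2cc3oc4cc(OCc5ccccc5)cc(OCc5ccccc5)c4c3c3Oc4c(OCc5ccccc5)cc(OCc5ccccc5)c(Oc5cc(OCc6ccccc6)cc(OCc6ccccc6)c5)c4Oc23)cc1
F5 | step 8 | 4,6-bis(benzyloxy)-3-[3,5-bis(benzyloxy)phenoxy]-2-fluorophenol | Oc1c(OCc2ccccc2)cc(OCc2ccccc2)c(Oc2cc(OCc3ccccc3)cc(OCc3ccccc3)c2)c1F
F6 | step 8 | 5-(benzyloxy)-2-[3,5-bis(benzyloxy)phenoxy]-3-fluoro-1,4-benzoquinone | O=C1C(OCc2ccccc2)=CC(=O)C(Oc2cc(OCc3ccccc3)cc(OCc3ccccc3)c2)=C1F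
F7 | step 8 | 5-(benzyloxy)-2-[3,5-bis(benzyloxy)phenoxy]-3-({7,9-bis(benzyloxy)-3-[(4-methoxybenzyl)oxy]dibenzo[b,d]furan-2-yl}oxy)-1,4-benzoquinone | O=C1C(OCc2ccccc2)=CC(=O)C(Oc2cc(OCc3ccccc3)cc(OCc3ccccc3)c2)=C1Oc1cc2c(cc1OCc1ccc(OC)cc1)oc1cc(OCc3ccccc3)cc(OCc3ccccc3)c12
F8 | step 8 | 5-(benzyloxy)-2-[3,5-bis(benzyloxy)phenoxy]-3-({7,9-bis(benzyloxy)-3-[(4-methoxybenzyl)oxy]dibenzo[b,d]furan-2-yl}oxy)benzene-1,4-diol | Oc1c(OCc2ccccc2)cc(O)c(Oc2cc(OCc3ccccc3)cc(OCc3ccccc3)c2)c1Oc1cc2c(cc1OCc1ccc(OC)cc1)oc1cc(OCc3ccccc3)cc(OCc3ccccc3)c12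
F9 | step 7 | 3-[3,5-bis(benzyloxy)phenoxy]-2,4,6-trifluorophenol | Oc1c(F)cc(F)c(Oc2cc(OCc3ccccc3)cc(OCc3ccccc3)c2)c1F
F10 | step 7 | 2-[3,5-bis(benzyloxy)phenoxy]-3,5-difluoro-1,4-benzoquinone | O=C1C(F)=CC(=O)C(Oc2cc(OCc3ccccc3)cc(OCc3ccccc3)c2)=C1F
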